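**Plan**

- Feature: apart from the methyl on C3, the two 8-hydroxy-5-methyl-3,4-dihydro-2H-cyclohepta[b]pyran-7-one halves are related by a C2 axis through the midpoint of the (1E,3E)-buta-1,3-diene. C2 and C2' are both R and each is bonded to one diene terminus, so both C2–diene bonds can be cut together.
- Retrosynthesis: the two O–CH3 bonds (tropolone protection), C4=O and C4'=O (put back), C3–CH3, then C2–diene and C2'–diene, giving two molecules of a tropone-fused pyran-4-one and a 1,4-diborylbuta-1,3-diene.
- The pyranone ring is cut at O1–C9a and C2–C3 (formamide acetal carbon) back to an acetyltropone. The tropone comes from a cyclohexadiene by insertion of C7 between C6 and C8, and the cyclohexadiene is cut at C4a–C5 and C9–C9a (Diels–Alder).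
- Forward: six-membered ring by Diels–Alder, one-carbon expansion to the seven-membered ring, dehydrogenation to the tropone, pyranone annulation, two-directional conjugate alkenylation joining the three pieces, C3 methylation on one side, removal of both C4 oxygens, demethylation.
- Stereochemistry: C2 and C2' from the (R)-BINAP–rhodium catalyst, C3 from alkylation of the C3 enolate anti to the C2 substituent, E,E geometry from syn hydroboration of buta-1,3-diyne.

Key step: step 9

Remark: the two tropolone tautomers (7-oxo-8-hydroxy and 8-oxo-7-hydroxy) interconvert, so the 7-methoxy-8-oxo ether carried here converges on the same tropolone as its 8-methoxy-7-oxo isomer. Locants follow cyclohepta[b]pyran numbering (O1, C2, C3, C4, C4a, C5 to C9, C9a).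

**Route**

Step 1
Reactants: 1 (E)-pent-3-en-2-one
Product: 2 (E)-2-(tert-butyldimethylsilyloxy)penta-1,3-diene
Conditions: LiN(iPr)2, THF, −78 °C; tBuMe2SiCl, DMPU, −78 → 0 °C
Reagents that add atoms: tert-butyldimethylsilyl chloride, CC(C)(C)[Si](C)(C)Cl
Why: Kinetic deprotonation of the methyl ketone and O-silylation of the cross-conjugated lithium enolate is the standard entry to 2-silyloxy-1,3-dienes and leaves the E propenyl geometry untouched.

Step 2
Reactants: 3 but-3-yn-2-one
Product: 4 4-bromobut-3-yn-2-one
Conditions: N-bromosuccinimide, AgNO3 (5 mol %), acetone, 25 °C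
Reagents that add atoms: N-bromosuccinimide, O=C1CCC(=O)N1Br
Why: Silver-catalysed electrophilic bromination of the terminal alkyne replaces the acetylenic hydrogen and gives an activated dienophile whose β-carbon carries a leaving group for the later oxygen substitution.

Step 3
Reactants: 2 (E)-2-(tert-butyldimethylsilyloxy)penta-1,3-diene; 4 4-bromobut-3-yn-2-one
Product: 5 1-[2-bromo-4-(tert-butyldimethylsilyloxy)-6-methylcyclohexa-1,4-dien-1-yl]ethan-1-one (racemic)
Conditions: toluene, 25 → 60 °C
Reagents that add atoms: none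
Why: Diels–Alder reaction in which the silyloxy group and the terminal methyl of 2 both direct the CH2 terminus to the bromine-bearing β-carbon of the ynone, so the acetyl group ends next to the methyl-bearing carbon and a skipped diene with an isolated silyl enol ether should result; the one sp3 stereocentre is racemic and is erased in step 5.

Step 4
Reactants: 5 1-[2-bromo-4-(tert-butyldimethylsilyloxy)-6-methylcyclohexa-1,4-dien-1-yl]ethan-1-one
Product: 7 5-acetyl-6-bromo-2-chloro-4-methylcyclohepta-2,5-dien-1-one (racemic), via dichlorocyclopropane adduct 6 (not isolated)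
Conditions: Cl3CCO2Na, MeOCH2CH2OMe, 85 °C; then Et3N·3HF, THF, 25 °C
Reagents that add atoms: sodium trichloroacetate, [Na+].[O-]C(=O)C(Cl)(Cl)Cl
Why: Electrophilic dichlorocarbene generated under neutral conditions should add only to the electron-rich silyl enol ether, and fluoride-triggered opening of the silyloxy dichlorocyclopropane with loss of chloride gives the one-carbon ring-expanded 2-chloro enone, the known dihalocarbene ring expansion of silyl enol ethers.

Step 5
Reactants: 7 5-acetyl-6-bromo-2-chloro-4-methylcyclohepta-2,5-dien-1-one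
Product: 8 5-acetyl-6-bromo-2-chloro-4-methylcyclohepta-2,4,6-trien-1-one
Conditions: DDQ, 1,4-dioxane, 80 °C
Reagents that add atoms: none
Why: Quinone dehydrogenation by hydride abstraction from the doubly allylic C4–H of the cycloheptatrienol tautomer gives a hydroxytropylium ion that loses a proton to the tropone, the usual way from dihydrotropones to tropones.

Step 6
Reactants: 8 5-acetyl-6-bromo-2-chloro-4-methylcyclohepta-2,4,6-trien-1-one
Product: 9 5-acetyl-2,6-dimethoxy-4-methylcyclohepta-2,4,6-trien-1-one
Conditions: NaOMe (2.2 equiv), MeOH, 0 → 25 °C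
Reagents that add atoms: sodium methoxide, [Na+].[O-]C
Why: 2-Halotropones and β-halo enones undergo addition–elimination with alkoxides at the halogen-bearing carbon, so both halides should be exchanged, the methoxy group at C2 becoming the protected tropolone oxygen and the one at C6 a leaving group for pyranone closure.

Step 7
Reactants: 9 5-acetyl-2,6-dimethoxy-4-methylcyclohepta-2,4,6-trien-1-one
Product: 11 7-methoxy-5-methylcyclohepta[b]pyran-4,8-dione, via enaminone 10 (not isolated)
Conditions: Me2NCH(OMe)2, toluene, 95 °C; then AcOH/H2O, 60 °C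
Reagents that add atoms: N,N-dimethylformamide dimethyl acetal, COC(OC)N(C)C; water, O
Why: Condensation of the methyl ketone with the formamide acetal gives the β-dimethylamino enone, whose acidic hydrolysis frees an enol oxygen that displaces the neighbouring vinylogous-ester methoxy group by six-membered addition–elimination, the enaminone variant of the chromone synthesis.

Step 8
Reactants: 12 1,4-bis(trimethylsilyl)buta-1,3-diyne; 13 4,4,5,5-tetramethyl-1,3,2-dioxaborolane (pinacolborane, 2.2 equiv, one molecule for each alkyne terminus)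
Product: 15 (1E,3E)-1,4-bis(4,4,5,5-tetramethyl-1,3,2-dioxaborolan-2-yl)buta-1,3-diene, via buta-1,3-diyne 14 (not isolated)
Conditions: K2CO3 (10 mol %), MeOH, 0 → 25 °C, N2 sweep through CaCl2 into THF at −78 °C; then 13 (2.2 equiv), Cp2Zr(H)Cl (10 mol %), Et3N (10 mol %), THF, 0 → 25 °C
Reagents that add atoms: 4,4,5,5-tetramethyl-1,3,2-dioxaborolane (the second equivalent of 13), CC1(C)OBOC1(C)C
Why: Methanolysis of the two alkynyl–silicon bonds releases buta-1,3-diyne, kept throughout as a cold dilute solution, and zirconocene-catalysed syn hydroboration (hydrozirconation of a terminal alkyne, then zirconium–boron exchange with pinacolborane) takes place once at each terminus, so two molecules of 13 are consumed per diyne and boron ends on both terminal carbons with E geometry at both double bonds.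

Step 9
Reactants: 11 7-methoxy-5-methylcyclohepta[b]pyran-4,8-dione (2.2 equiv); 15 (1E,3E)-1,4-bis(4,4,5,5-tetramethyl-1,3,2-dioxaborolan-2-yl)buta-1,3-diene
Product: 16 (2R,2'R)-2,2'-[(1E,3E)-buta-1,3-diene-1,4-diyl]bis(7-methoxy-5-methyl-2,3-dihydrocyclohepta[b]pyran-4,8-dione)
Conditions: Rh(acac)(C2H4)2 (6 mol %), (R)-BINAP (7 mol %), K3PO4 (0.5 equiv), 1,4-dioxane/H2O 10:1, 50 °C
Reagents that add atoms: none
Why: Transmetalation of one alkenyl–boron terminus of 15 to the hydroxo(BINAP) complex of monovalent rhodium gives an alkenylrhodium species that inserts the C2=C3 bond of 11 in a syn fashion, and hydrolysis of the oxa-π-allyl rhodium enolate releases the ketone and regenerates the hydroxo complex; the same cycle at the second terminus joins a second molecule of 11, so the C2–diene and C2'–diene bonds are formed and no ring is closed. The closest known reaction type is the Hayashi–Miyaura asymmetric 1,4-addition of alkenylboron reagents to cyclic enones and chromones. Both new stereocentres, C2 and C2', are set by the catalyst: by analogy with the carbocyclic enone series (R)-BINAP is expected to deliver the alkenyl group to the face that gives R, which should be confirmed on the first adduct, and because the two acceptors are identical the major product should be the homochiral C2-symmetric diketone while residual facial error ends mainly in the separable meso isomer. The step needs site selectivity for C2 over the tropone ring, which the substrate should secure because C2 is the only β-carbon on a disubstituted alkene outside the tropone π-system (C5 and C9a are fully substituted, and attack at C6 would break the tropone conjugation at a trisubstituted methoxy-bearing alkene). It also needs retention of the E geometry, which alkenyl transfer from boron to rhodium provides.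

Step 10
Reactants: 16 (2R,2'R)-2,2'-[(1E,3E)-buta-1,3-diene-1,4-diyl]bis(7-methoxy-5-methyl-2,3-dihydrocyclohepta[b]pyran-4,8-dione)
Product: 17 (2S,3S)-7-methoxy-2-{(1E,3E)-4-[(2R)-7-methoxy-5-methyl-4,8-dioxo-2,3,4,8-tetrahydrocyclohepta[b]pyran-2-yl]buta-1,3-dien-1-yl}-3,5-dimethyl-2,3-dihydrocyclohepta[b]pyran-4,8-dione (2,3-trans; C2 keeps the spatial arrangement of 16, the letter changes only through the priority rules)
Conditions: LiN(SiMe3)2 (0.9 equiv), THF, −78 °C; MeI, DMPU, −78 → −40 °C; AcOH quench
Reagents that add atoms: iodomethane, CI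
Why: Kinetic lithium enolate formation at C3 of one of the two equivalent ketones with a deficit of base and SN2 methylation anti to the C2 dienyl substituent should set the 2,3-trans relationship by substrate control, the low temperature suppressing β-elimination of the ring oxygen; unreacted 16 is recycled.

Step 11
Reactants: 17 the mono-C3-methyl diketone
Product: 18 the 4,4'-diol of 17, 4-hydroxy-2-{(1E,3E)-4-[4-hydroxy-7-methoxy-5-methyl-8-oxo-2,3,4,8-tetrahydrocyclohepta[b]pyran-2-yl]buta-1,3-dien-1-yl}-7-methoxy-3,5-dimethyl-3,4-dihydrocyclohepta[b]pyran-8(2H)-one (C2, C3 and C2' as in 17; both epimers at C4 and C4')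
Conditions: NaBH4, CeCl3·7H2O, MeOH/THF, −40 → 0 °C
Reagents that add atoms: none
Why: Luche conditions should effect 1,2-hydride addition to the two C4 ketones while the less electrophilic tropone carbonyls and the diene are left alone, and the new carbinol centres are uncontrolled because they are removed in step 13.

Step 12
Reactants: 18 the 4,4'-diol
Product: 19 the 4,4'-bis(O-phenoxythiocarbonyl) derivative of 18 (C2, C3 and C2' as in 17; both epimers at C4 and C4')
Conditions: PhOC(S)Cl (2.5 equiv), pyridine, DMAP (20 mol %), CH2Cl2, 0 → 25 °C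
Reagents that add atoms: O-phenyl chlorothionoformate, S=C(Cl)Oc1ccccc1
Why: Acylation of the two secondary alcohols with the chlorothionoformate under weakly basic conditions gives the thiocarbonates needed for Barton–McCombie deoxygenation without a strong base or a nucleophilic amine that could attack the methoxytropone.

Step 13
Reactants: 19 the 4,4'-bis(O-phenoxythiocarbonyl) derivative
Product: 20 (2R,3R)-7-methoxy-2-{(1E,3E)-4-[(2R)-7-methoxy-5-methyl-8-oxo-2,3,4,8-tetrahydrocyclohepta[b]pyran-2-yl]buta-1,3-dien-1-yl}-3,5-dimethyl-3,4-dihydrocyclohepta[b]pyran-8(2H)-one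
Conditions: Bu3SnH, AIBN (20 mol %), toluene, 80 °C
Reagents that add atoms: none
Why: Barton–McCombie deoxygenation, in which the stannyl radical adds to sulfur and the C4–O bond fragments to a radical stabilised by the troponoid ring that is quenched by the tin hydride, should remove both C4 oxygens without touching C2, C3 or the diene.

Step 14
Reactants: 20 the bis(methyl ether)
Product: 21 (2R,3R)-8-hydroxy-2-{(1E,3E)-4-[(2R)-8-hydroxy-5-methyl-7-oxo-2,3,4,7-tetrahydrocyclohepta[b]pyran-2-yl]buta-1,3-dien-1-yl}-3,5-dimethyl-3,4-dihydrocyclohepta[b]pyran-7(2H)-one (CNP0332980.1)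
Conditions: LiCl (10 equiv), DMF, 110 °C; aq NH4Cl work-up
Reagents that add atoms: none
Why: Chloride should attack the two O-methyl carbons in an SN2 dealkylation assisted by lithium chelation between the tropone carbonyl and the methoxy oxygen, releasing both tropolones, whose tautomers equilibrate to the target.

**Compound list**

1 | (E)-pent-3-en-2-one | C/C=C/C(C)=O | starting material
2 | (E)-2-(tert-butyldimethylsilyloxy)penta-1,3-diene | C=C(O[Si](C)(C)C(C)(C)C)/C=C/C | intermediate
3 | but-3-yn-2-one | CC(=O)C#C | starting material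
4 | 4-bromobut-3-yn-2-one | CC(=O)C#CBr | intermediate
5 | 1-[2-bromo-4-(tert-butyldimethylsilyloxy)-6-methylcyclohexa-1,4-dien-1-yl]ethan-1-one (racemic) | CC(=O)C1=C(Br)CC(O[Si](C)(C)C(C)(C)C)=CC1C | intermediate
6 | 1-[3-bromo-1-(tert-butyldimethylsilyloxy)-7,7-dichloro-5-methylbicyclo[4.1.0]hept-3-en-4-yl]ethan-1-one (racemic, diastereomer mixture) | CC(=O)C1=C(Br)CC2(O[Si](C)(C)C(C)(C)C)C(C1C)C2(Cl)Cl | intermediate (not isolated)
7 | 5-acetyl-6-bromo-2-chloro-4-methylcyclohepta-2,5-dien-1-one (racemic) | CC(=O)C1=C(Br)CC(=O)C(Cl)=CC1C | intermediate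
8 | 5-acetyl-6-bromo-2-chloro-4-methylcyclohepta-2,4,6-trien-1-one | O=C1C(Cl)=CC(C)=C(C(C)=O)C(Br)=C1 | intermediate
9 | 5-acetyl-2,6-dimethoxy-4-methylcyclohepta-2,4,6-trien-1-one | O=C1C(OC)=CC(C)=C(C(C)=O)C(OC)=C1 | intermediate
10 | 5-[(2E)-3-(dimethylamino)prop-2-enoyl]-2,6-dimethoxy-4-methylcyclohepta-2,4,6-trien-1-one | O=C1C(OC)=CC(C)=C(C(=O)/C=C/N(C)C)C(OC)=C1 | intermediate (not isolated)
11 | 7-methoxy-5-methylcyclohepta[b]pyran-4,8-dione | CC1=C2C(=O)C=COC2=CC(=O)C(OC)=C1 | intermediate
12 | 1,4-bis(trimethylsilyl)buta-1,3-diyne | C[Si](C)(C)C#CC#C[Si](C)(C)C | starting material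
13 | 4,4,5,5-tetramethyl-1,3,2-dioxaborolane (pinacolborane) | CC1(C)OBOC1(C)C | starting material
14 | buta-1,3-diyne | C#CC#C | intermediate (not isolated)
15 | (1E,3E)-1,4-bis(4,4,5,5-tetramethyl-1,3,2-dioxaborolan-2-yl)buta-1,3-diene | CC1(C)OB(/C=C/C=C/B2OC(C)(C)C(C)(C)O2)OC1(C)C | intermediate
16 | (2R,2'R)-2,2'-[(1E,3E)-buta-1,3-diene-1,4-diyl]bis(7-methoxy-5-methyl-2,3-dihydrocyclohepta[b]pyran-4,8-dione) | CC1=C2C(=O)C[C@H](/C=C/C=C/[C@H]3CC(=O)C4=C(C)C=C(OC)C(=O)C=C4O3)OC2=CC(=O)C(OC)=C1 | intermediate
17 | (2S,3S)-7-methoxy-2-{(1E,3E)-4-[(2R)-7-methoxy-5-methyl-4,8-dioxo-2,3,4,8-tetrahydrocyclohepta[b]pyran-2-yl]buta-1,3-dien-1-yl}-3,5-dimethyl-2,3-dihydrocyclohepta[b]pyran-4,8-dione (2,3-trans) | CC1=C2C(=O)[C@@H](C)[C@H](/C=C/C=C/[C@H]3CC(=O)C4=C(C)C=C(OC)C(=O)C=C4O3)OC2=CC(=O)C(OC)=C1 | intermediate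
18 | 4,4'-diol of 17 (C2, C3, C2' as in 17; epimers at C4 and C4') | CC1=C2C(O)[C@@H](C)[C@H](/C=C/C=C/[C@H]3CC(O)C4=C(C)C=C(OC)C(=O)C=C4O3)OC2=CC(=O)C(OC)=C1 | intermediate
19 | 4,4'-bis(O-phenoxythiocarbonyl) derivative of 18 (C2, C3, C2' as in 17; epimers at C4 and C4') | CC1=C2C(OC(=S)Oc5ccccc5)[C@@H](C)[C@H](/C=C/C=C/[C@H]3CC(OC(=S)Oc6ccccc6)C4=C(C)C=C(OC)C(=O)C=C4O3)OC2=CC(=O)C(OC)=C1 | intermediate
20 | (2R,3R)-7-methoxy-2-{(1E,3E)-4-[(2R)-7-methoxy-5-methyl-8-oxo-2,3,4,8-tetrahydrocyclohepta[b]pyran-2-yl]buta-1,3-dien-1-yl}-3,5-dimethyl-3,4-dihydrocyclohepta[b]pyran-8(2H)-one | CC1=C2C[C@@H](C)[C@H](/C=C/C=C/[C@H]3CCC4=C(C)C=C(OC)C(=O)C=C4O3)OC2=CC(=O)C(OC)=C1 | intermediate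
21 | (2R,3R)-8-hydroxy-2-{(1E,3E)-4-[(2R)-8-hydroxy-5-methyl-7-oxo-2,3,4,7-tetrahydrocyclohepta[b]pyran-2-yl]buta-1,3-dien-1-yl}-3,5-dimethyl-3,4-dihydrocyclohepta[b]pyran-7(2H)-one | Cc1cc(=O)c(O)cc2c1C[C@@H](C)[C@H](/C=C/C=C/[C@H]1CCc3c(C)cc(=O)c(O)cc3O1)O2 | target

**Summary**

Total step count: 14. Longest linear sequence: 12 steps (steps 1, 3, 4, 5, 6, 7, 9, 10, 11, 12, 13, 14).

Steps most likely to fail:

Step 9. The second alkenyl transfer may lose out to protodeboronation of the remaining dienyl–boron terminus, rhodium may insert into the tropone ring instead of the pyranone, and facial selectivity may leak into the meso isomer. The fallback sets out from 11 and makes the central diene bond last, so that each molecule undergoes only one conjugate addition. Rhodium/(R)-BINAP addition of commercial (E)-2-(trimethylsilyl)ethenylboronic acid pinacol ester to 11 should give (2R)-7-methoxy-5-methyl-2-[(E)-2-(trimethylsilyl)ethenyl]-2,3-dihydrocyclohepta[b]pyran-4,8-dione F1. Iododesilylation with N-iodosuccinimide in MeCN should give (2R)-2-[(E)-2-iodoethenyl]-7-methoxy-5-methyl-2,3-dihydrocyclohepta[b]pyran-4,8-dione F2 with retention of geometry. Stannylative homocoupling of F2 with Pd(PPh3)4 and Me3SnSnMe3 in toluene, a neutral medium, joins two molecules at the iodine-bearing carbons and comes back to the route at 16.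

Step 10. Methylation of a C2-symmetric diketone is statistical, so over-methylation of the second ketone competes. In addition the C3 enolate may expel the ring oxygen by β-elimination, which would open the pyran ring and erode the C2 configuration. The fallback sets out from 11 and 15 and desymmetrises before the second ring is attached. With 15 in threefold excess, the conjugate addition of step 9 should stop at (2R)-7-methoxy-5-methyl-2-[(1E,3E)-4-(4,4,5,5-tetramethyl-1,3,2-dioxaborolan-2-yl)buta-1,3-dien-1-yl]-2,3-dihydrocyclohepta[b]pyran-4,8-dione F3. Its single ketone can be taken fully to the lithium enolate (LiN(SiMe3)2, −78 °C, MeI) to give the 2,3-trans methylated boronate (2S,3S)-7-methoxy-3,5-dimethyl-2-[(1E,3E)-4-(4,4,5,5-tetramethyl-1,3,2-dioxaborolan-2-yl)buta-1,3-dien-1-yl]-2,3-dihydrocyclohepta[b]pyran-4,8-dione F4. A second rhodium/(R)-BINAP addition of F4 to 11 comes back to the route at 17.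

Step 14. The temperature needed for chloride dealkylation may ionise the dienylic C2–O1 bonds or degrade the polyene, and the second methyl group may be removed incompletely. The fallback sets out from 20 and cleaves the other bond of each ether: LiOH in THF/H2O at 40 °C, then buffering to pH 5. Hydroxide adds to the methoxy-bearing α-carbon C7 of each tropone and methoxide leaves, as in the saponification of a vinylogous ester, which comes back to the route at 21 without a new isolated compound.

Further compounds
F1 | step 9 | (2R)-7-methoxy-5-methyl-2-[(E)-2-(trimethylsilyl)ethenyl]-2,3-dihydrocyclohepta[b]pyran-4,8-dione | CC1=C2C(=O)C[C@H](/C=C/[Si](C)(C)C)OC2=CC(=O)C(OC)=C1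
F2 | step 9 | (2R)-2-[(E)-2-iodoethenyl]-7-methoxy-5-methyl-2,3-dihydrocyclohepta[b]pyran-4,8-dione | CC1=C2C(=O)C[C@H](/C=C/I)OC2=CC(=O)C(OC)=C1
F3 | step 10 | (2R)-7-methoxy-5-methyl-2-[(1E,3E)-4-(4,4,5,5-tetramethyl-1,3,2-dioxaborolan-2-yl)buta-1,3-dien-1-yl]-2,3-dihydrocyclohepta[b]pyran-4,8-dione | CC1=C2C(=O)C[C@H](/C=C/C=C/B3OC(C)(C)C(C)(C)O3)OC2=CC(=O)C(OC)=C1
F4 | step 10 | (2S,3S)-7-methoxy-3,5-dimethyl-2-[(1E,3E)-4-(4,4,5,5-tetramethyl-1,3,2-dioxaborolan-2-yl)buta-1,3-dien-1-yl]-2,3-dihydrocyclohepta[b]pyran-4,8-dione | CC1=C2C(=O)[C@@H](C)[C@H](/C=C/C=C/B3OC(C)(C)C(C)(C)O3)OC2=CC(=O)C(OC)=C1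
F0 | step 14 | none | none
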